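**Retrosynthetic overview**
- The last C–C bond joins flavone C2 to dihydrobenzofuran C5. It comes from a Suzuki–Miyaura coupling of a C5 boronate with a 2-chlorochromone (rings A and C), and all silyl groups leave in the final step.
- The strategy rests on the O1–C2H(CMe2OH)–C3H(OH) segment of the dihydrofuran ring fused to ring B. It is the constitutional isomer of the O1–CMe2–C3H(OH)–C4H(OH) segment of a trans-2,2-dimethylchroman-3,4-diol.
- Key disconnection: O1 moves from CMe2 to an activated C3 with inversion and water enters at CMe2, so the six-membered pyran contracts to the five-membered dihydrofuran.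
- The chroman-3-ol comes from 8-bromo-2,2-dimethylchromene by asymmetric epoxidation, hydroxide opening at C4, silylation of the C4 oxygen and Stille prenylation.
- Ring order: the pyran forms (Claisen rearrangement and electrocyclisation), then the oxirane forms and is opened, then the dihydrofuran forms by contraction. The chromone pyranone is built separately, and no ring forms after the coupling.

Key step: step 7

Assumption: 3,3-dichloroacrylic acid is taken as purchasable. Atoms are numbered as in chroman (O1, C2 = CMe2, C3, C4, C4a–C8a) up to the key step and as in 2,3-dihydrobenzofuran (O1, C2, C3, C3a–C7a) after it. The target SMILES reads as the trans-(2R,3R) isomer.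

**Step 1**
Reactants: 1 2-bromophenol; 2 3-chloro-3-methylbut-1-yne
Product: 3 1-bromo-2-(2-methylbut-3-yn-2-yloxy)benzene
Conditions: K2CO3, KI (cat.), CuI (cat.), DMF, 65 °C
Reagents that add atoms: none
Why: Copper-assisted Williamson-type O-alkylation of a phenoxide with the tertiary propargylic chloride is the standard entry to aryl 1,1-dimethylpropargyl ethers and leaves the aryl bromide untouched.

**Step 2**
Reactants: 3 1-bromo-2-(2-methylbut-3-yn-2-yloxy)benzene
Product: 5 8-bromo-2,2-dimethyl-2H-chromene, via allenylphenol 4 (not isolated)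
Conditions: N,N-diethylaniline, 190 °C
Reagents that add atoms: none
Why: Aromatic propargyl Claisen rearrangement to the only free ortho carbon gives allenylphenol 4 after tautomerisation, and a 1,5-hydrogen shift followed by oxa-6π electrocyclisation closes the pyran ring.

**Step 3**
Reactants: 5 8-bromo-2,2-dimethyl-2H-chromene
Product: 6 (3S,4S)-8-bromo-3,4-epoxy-2,2-dimethylchroman
Conditions: [(S,S)-N,N'-bis(3,5-di-tert-butylsalicylidene)cyclohexane-1,2-diaminato]manganese chloride (cat.), aq. NaOCl (pH 11.3, Na2HPO4), 4-phenylpyridine N-oxide (cat.), CH2Cl2, 0 °C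
Reagents that add atoms: sodium hypochlorite, [Na+].[O-]Cl
Why: In this Jacobsen–Katsuki epoxidation, for which cis-configured 2,2-dimethylchromenes are a privileged substrate class, the (S,S)-salen complex of trivalent manganese delivers oxygen to one face of C3=C4 and sets C3 and C4 both as S while no other alkene is present.

**Step 4**
Reactants: 6 (3S,4S)-8-bromo-3,4-epoxy-2,2-dimethylchroman
Product: 7 (3S,4R)-8-bromo-2,2-dimethylchroman-3,4-diol
Conditions: aq. KOH, DMSO, 80 °C
Reagents that add atoms: water, O
Why: In this SN2 epoxide opening, hydroxide attacks the benzylic C4 with inversion to give the trans-diol, basic conditions and the electron-poor bromoarene suppress a benzylic cation that would leak to the cis-diol, and attack at C3, which would give the enantiomer, is blocked by the adjacent quaternary C2.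

**Step 5**
Reactants: 7 (3S,4R)-8-bromo-2,2-dimethylchroman-3,4-diol
Product: 8 (3S,4R)-8-bromo-4-(tert-butyldimethylsilyloxy)-2,2-dimethylchroman-3-ol
Conditions: TBSCl (1.05 equiv), imidazole, DMF, 0 °C → rt
Reagents that add atoms: tert-butyldimethylsilyl chloride, C[Si](C)(Cl)C(C)(C)C
Why: The silylation should be regioselective because the benzylic C4–OH is the more accessible hydroxyl, C3–OH being neopentyl-like next to CMe2, and any base-induced silyl migration also ends on the less crowded C4 oxygen.

**Step 6**
Reactants: 8 (3S,4R)-8-bromo-4-(tert-butyldimethylsilyloxy)-2,2-dimethylchroman-3-ol; 9 tributyl(3-methylbut-2-enyl)stannane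
Product: 10 (3S,4R)-4-(tert-butyldimethylsilyloxy)-2,2-dimethyl-8-(3-methylbut-2-enyl)chroman-3-ol
Conditions: Pd(PPh3)4 (cat.), DMF, 100 °C, degassed
Reagents that add atoms: none
Why: In this Stille coupling, zerovalent palladium inserts into C8–Br, the prenyl group is transferred from tin, and reductive elimination at the less substituted allyl terminus gives the linear prenyl arene under neutral conditions that tolerate the free C3–OH and the silyl ether.

**Step 7**
Reactants: 10 (3S,4R)-4-(tert-butyldimethylsilyloxy)-2,2-dimethyl-8-(3-methylbut-2-enyl)chroman-3-ol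
Product: 13 2-[(2R,3R)-3-(tert-butyldimethylsilyloxy)-7-(3-methylbut-2-enyl)-2,3-dihydrobenzofuran-2-yl]propan-2-ol, via C3 triflate 11 (not isolated), via tertiary carbocation 12 (not isolated)
Conditions: Tf2O, 2,6-di-tert-butylpyridine, CH2Cl2, −78 → −30 °C; then transfer into NaHCO3, THF/H2O, 0 °C → rt
Reagents that add atoms: water, O; triflic anhydride, O=S(=O)(OS(=O)(=O)C(F)(F)F)C(F)(F)F (its CF3SO2 group is found only in 11)
Why: The non-nucleophilic base lets Tf2O turn the C3 hydroxyl into triflate 11 without displacing it; in the trans-diequatorial half-chair of 11 the C2–O1 bond lies antiperiplanar to C3–OTf, so a lone pair of O1 attacks C3 from the rear while C2–O1 breaks, the charge ends on the CMe2 carbon (cation 12), and water captures it as the tertiary alcohol. The closest known reaction type is the 1,2-aryloxy shift with ring contraction that activated 2,2-dimethylchroman-3-ols (sulfonates, fluorinating or Mitsunobu activation) undergo to 2-substituted 2,3-dihydrobenzofurans, water being merely a less usual trap. The dihydrofuran ring closes by intramolecular SN2 displacement, 3-exo-tet across the O1–C2–C3 bridge and 5-exo-tet when counted through C8a, C4a and C4, and the pyran ring is lost in the same event. The one new stereocentre, dihydrobenzofuran C2, arises by stereospecific inversion of chroman C3 (3S becomes 2R), whose configuration stems from the epoxidation, while the silyloxy carbon is untouched and stays R, so the trans-diol monoether gives the trans product. The step needs migration of O1 in preference to the C4–C4a bond (also antiperiplanar, a semipinacol-type shift) and to methyl, hydride or silyloxy participation (all gauche in this conformer), and it needs hydration in preference to proton loss or attack by the prenyl alkene. The lone pair on O1, the tertiary migration origin, the weak donor ability of the silyl ether oxygen and an aryl π system held out of alignment with the C3–O σ* orbital favour the first, a large excess of water in bicarbonate buffer favours the second, and attack of water at C3 instead of CMe2 would only return 10.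

**Step 8**
Reactants: 13 2-[(2R,3R)-3-(tert-butyldimethylsilyloxy)-7-(3-methylbut-2-enyl)-2,3-dihydrobenzofuran-2-yl]propan-2-ol
Product: 14 (2R,3R)-3-(tert-butyldimethylsilyloxy)-7-(3-methylbut-2-enyl)-2-[2-(triethylsilyloxy)propan-2-yl]-2,3-dihydrobenzofuran
Conditions: TESOTf, 2,6-lutidine, CH2Cl2, −78 → 0 °C
Reagents that add atoms: triethylsilyl triflate, CC[Si](CC)(CC)OS(=O)(=O)C(F)(F)F
Why: Silylation of the hindered tertiary alcohol with a silyl triflate and a hindered pyridine base removes the only O–H, which would otherwise consume boron reagent in the next step, and the group leaves with the others at the end.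

**Step 9**
Reactants: 14 (2R,3R)-3-(tert-butyldimethylsilyloxy)-7-(3-methylbut-2-enyl)-2-[2-(triethylsilyloxy)propan-2-yl]-2,3-dihydrobenzofuran
Product: 15 (2R,3R)-3-(tert-butyldimethylsilyloxy)-7-(3-methylbut-2-enyl)-5-(4,4,5,5-tetramethyl-1,3,2-dioxaborolan-2-yl)-2-[2-(triethylsilyloxy)propan-2-yl]-2,3-dihydrobenzofuran
Conditions: [Ir(OMe)(cod)]2 (cat.), 4,4'-di-tert-butyl-2,2'-bipyridine (cat.), B2pin2, THF, 70 °C
Reagents that add atoms: bis(pinacolato)diboron, CC1(C)OB(OC1(C)C)B1OC(C)(C)C(C)(C)O1
Why: Iridium-catalysed aromatic C–H borylation is sterically governed, and in this 1,2,3-trisubstituted benzene only C5–H has no ortho substituent (C4–H is shielded by the silyloxy carbon C3 and C6–H by the prenyl CH2), while the trisubstituted alkene is a poor partner for hydroboration.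

**Step 10**
Reactants: 16 phloroglucinol; 17 3,3-dichloroacrylic acid
Product: 20 2-chloro-5,7-dihydroxy-4H-chromen-4-one, via 3,3-dichloroacryloyl chloride 18 (not isolated), via dichlorovinyl ketone 19 (not isolated)
Conditions: 17, (COCl)2, DMF (cat.), CH2Cl2, rt, concentrate; 16, AlCl3, CH2Cl2/MeNO2, 0 → 40 °C; ice/HCl; then NaHCO3, acetone/H2O, rt
Reagents that add atoms: oxalyl chloride, O=C(Cl)C(=O)Cl (its chlorine is found only in 18)
Why: Friedel–Crafts C-acylation of the symmetric triphenol, followed by intramolecular addition–elimination of an ortho hydroxyl on the β,β-dichlorovinyl ketone, places the remaining chlorine at chromone C2, whereas chlorination of the tautomeric 4-hydroxycoumarin would put it on the carbon that has to be the flavone carbonyl.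

**Step 11**
Reactants: 20 2-chloro-5,7-dihydroxy-4H-chromen-4-one
Product: 21 2-chloro-5,7-bis(triisopropylsilyloxy)-4H-chromen-4-one
Conditions: TIPSOTf (2.5 equiv), 2,6-lutidine, CH2Cl2, 0 °C → rt
Reagents that add atoms: triisopropylsilyl triflate, CC(C)[Si](C(C)C)(C(C)C)OS(=O)(=O)C(F)(F)F
Why: O-silylation with a silyl triflate also reaches the hydrogen-bonded C5–OH, the hindered base avoids the addition–elimination at C2 that nucleophilic amines would cause, and triisopropylsilyl aryl ethers are chosen for their resistance to the mild base of the coupling.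

**Step 12**
Reactants: 15 the C5 pinacol boronate; 21 2-chloro-5,7-bis(triisopropylsilyloxy)-4H-chromen-4-one
Product: 22 2-[(2R,3R)-3-(tert-butyldimethylsilyloxy)-7-(3-methylbut-2-enyl)-2-[2-(triethylsilyloxy)propan-2-yl]-2,3-dihydrobenzofuran-5-yl]-5,7-bis(triisopropylsilyloxy)-4H-chromen-4-one
Conditions: Pd(dppf)Cl2 (cat.), K3PO4, 1,4-dioxane/H2O (10:1), 60 °C
Reagents that add atoms: none
Why: In this Suzuki–Miyaura coupling the C2–Cl bond of a 2-chlorochromone behaves as a vinylogous acid chloride that adds readily to zerovalent palladium, a coupling type known to give flavones, and neither the stereocentres nor the prenyl group take part.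

**Step 13**
Reactants: 22 the fully silylated flavone
Product: 23 5,7-dihydroxy-2-[(2R,3R)-3-hydroxy-2-(2-hydroxypropan-2-yl)-7-(3-methylbut-2-enyl)-2,3-dihydrobenzofuran-5-yl]-4H-chromen-4-one
Conditions: TBAF, AcOH, THF, 0 °C → rt
Reagents that add atoms: none
Why: Fluoride-induced cleavage of all four Si–O bonds under acetic acid buffering avoids the strong acid that would dehydrate the benzylic C3 alcohol to a benzofuran or cyclise the prenyl group, and it does not touch C2 or C3.

**Compound list**
1 | 2-bromophenol | Oc1ccccc1Br | starting material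
2 | 3-chloro-3-methylbut-1-yne | C#CC(C)(C)Cl | starting material
3 | 1-bromo-2-(2-methylbut-3-yn-2-yloxy)benzene | C#CC(C)(C)Oc1ccccc1Br | intermediate
4 | 2-bromo-6-(3-methylbuta-1,2-dienyl)phenol | CC(C)=C=Cc1cccc(Br)c1O | intermediate
5 | 8-bromo-2,2-dimethyl-2H-chromene | CC1(C)C=Cc2cccc(Br)c2O1 | intermediate
6 | (3S,4S)-8-bromo-3,4-epoxy-2,2-dimethylchroman | Brc1cccc2c1OC(C)(C)[C@H]3O[C@@H]23 | intermediate
7 | (3S,4R)-8-bromo-2,2-dimethylchroman-3,4-diol (trans) | Brc1cccc2c1OC(C)(C)[C@@H](O)[C@@H]2O | intermediate
8 | (3S,4R)-8-bromo-4-(tert-butyldimethylsilyloxy)-2,2-dimethylchroman-3-ol | Brc1cccc2c1OC(C)(C)[C@@H](O)[C@@H]2O[Si](C)(C)C(C)(C)C | intermediate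
9 | tributyl(3-methylbut-2-enyl)stannane | CCCC[Sn](CCCC)(CCCC)CC=C(C)C | starting material
10 | (3S,4R)-4-(tert-butyldimethylsilyloxy)-2,2-dimethyl-8-(3-methylbut-2-enyl)chroman-3-ol | CC(C)=CCc1cccc2c1OC(C)(C)[C@@H](O)[C@@H]2O[Si](C)(C)C(C)(C)C | intermediate
11 | (3S,4R)-4-(tert-butyldimethylsilyloxy)-2,2-dimethyl-8-(3-methylbut-2-enyl)chroman-3-yl trifluoromethanesulfonate | CC(C)=CCc1cccc2c1OC(C)(C)[C@@H](OS(=O)(=O)C(F)(F)F)[C@@H]2O[Si](C)(C)C(C)(C)C | intermediate
12 | 2-[3-(tert-butyldimethylsilyloxy)-7-(3-methylbut-2-enyl)-2,3-dihydrobenzofuran-2-yl]propan-2-ylium, spatial arrangement as in 13 | CC(C)=CCc1cccc2c1O[C@@H]([C+](C)C)[C@@H]2O[Si](C)(C)C(C)(C)C | intermediate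
13 | 2-[(2R,3R)-3-(tert-butyldimethylsilyloxy)-7-(3-methylbut-2-enyl)-2,3-dihydrobenzofuran-2-yl]propan-2-ol | CC(C)=CCc1cccc2c1O[C@@H](C(C)(C)O)[C@@H]2O[Si](C)(C)C(C)(C)C | intermediate
14 | (2R,3R)-3-(tert-butyldimethylsilyloxy)-7-(3-methylbut-2-enyl)-2-[2-(triethylsilyloxy)propan-2-yl]-2,3-dihydrobenzofuran | CC(C)=CCc1cccc2c1O[C@@H](C(C)(C)O[Si](CC)(CC)CC)[C@@H]2O[Si](C)(C)C(C)(C)C | intermediate
15 | 5-(4,4,5,5-tetramethyl-1,3,2-dioxaborolan-2-yl) derivative of 14, (2R,3R) | CC(C)=CCc1cc(B3OC(C)(C)C(C)(C)O3)cc2c1O[C@@H](C(C)(C)O[Si](CC)(CC)CC)[C@@H]2O[Si](C)(C)C(C)(C)C | intermediate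
16 | phloroglucinol | Oc1cc(O)cc(O)c1 | starting material
17 | 3,3-dichloroacrylic acid | OC(=O)C=C(Cl)Cl | starting material
18 | 3,3-dichloroacryloyl chloride | O=C(Cl)C=C(Cl)Cl | intermediate
19 | 3,3-dichloro-1-(2,4,6-trihydroxyphenyl)prop-2-en-1-one | O=C(C=C(Cl)Cl)c1c(O)cc(O)cc1O | intermediate
20 | 2-chloro-5,7-dihydroxy-4H-chromen-4-one | O=c1cc(Cl)oc2cc(O)cc(O)c12 | intermediate
21 | 2-chloro-5,7-bis(triisopropylsilyloxy)-4H-chromen-4-one | O=c1cc(Cl)oc2cc(O[Si](C(C)C)(C(C)C)C(C)C)cc(O[Si](C(C)C)(C(C)C)C(C)C)c12 | intermediate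
22 | fully silylated flavone, (2R,3R) | CC(C)=CCc1cc(-c2cc(=O)c3c(O[Si](C(C)C)(C(C)C)C(C)C)cc(O[Si](C(C)C)(C(C)C)C(C)C)cc3o2)cc2c1O[C@@H](C(C)(C)O[Si](CC)(CC)CC)[C@@H]2O[Si](C)(C)C(C)(C)C | intermediate
23 | 5,7-dihydroxy-2-[(2R,3R)-3-hydroxy-2-(2-hydroxypropan-2-yl)-7-(3-methylbut-2-enyl)-2,3-dihydrobenzofuran-5-yl]-4H-chromen-4-one | CC(C)=CCc1cc(-c2cc(=O)c3c(O)cc(O)cc3o2)cc2c1O[C@@H](C(C)(C)O)[C@@H]2O | target

**Step count**
- Total step count: 13.
- Longest linear sequence: 11 (steps 1–9, 12 and 13). Steps 10 and 11 form the side branch.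

**Steps most likely to fail**

*Step 7.* The tertiary cation may lose a proton faster than water captures it, the prenyl alkene may intercept it, or the C4–C4a bond may migrate in competition with O1.
- The fallback separates contraction from hydration and runs both before the prenyl group is present. It sets out from 8 and returns at 13.
- Compound 8 is triflated in dry CH2Cl2 (Tf2O, 2,6-di-tert-butylpyridine) to (3S,4R)-8-bromo-4-(tert-butyldimethylsilyloxy)-2,2-dimethylchroman-3-yl triflate F1.
- F1 is allowed to warm without any nucleophile. The same aryloxy shift then ends in deliberate proton loss, the documented outcome in non-nucleophilic media, and gives (2S,3R)-7-bromo-3-(tert-butyldimethylsilyloxy)-2-(prop-1-en-2-yl)-2,3-dihydrobenzofuran F2.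
- Mukaiyama hydration of the only alkene (Co(acac)2, PhSiH3, O2, i-PrOH/THF) installs the tertiary hydroxyl in the Markovnikov sense and gives 2-[(2R,3R)-7-bromo-3-(tert-butyldimethylsilyloxy)-2,3-dihydrobenzofuran-2-yl]propan-2-ol F3.
- Stille coupling of F3 with 9 (Pd(PPh3)4, DMF) delivers 13.

*Step 10.* Acylation of the free triphenol may be unselective between carbon and oxygen or go beyond monoacylation. The C2–Cl bond may also hydrolyse during the aqueous quench.
- The fallback moves the chemistry onto a monophenol with robust ether protection and removes that protection before the coupling. It sets out from 18 (made from 17 as before) and returns at 20.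
- Acid chloride 18 esterifies commercial 3,5-dimethoxyphenol (COc1cc(O)cc(OC)c1; Et3N, CH2Cl2) to 3,5-dimethoxyphenyl 3,3-dichloroacrylate F4.
- Fries rearrangement (AlCl3) gives 3,3-dichloro-1-(2-hydroxy-4,6-dimethoxyphenyl)prop-2-en-1-one F5.
- Dilute aqueous NaOH closes F5 to 2-chloro-5,7-dimethoxy-4H-chromen-4-one F6.
- BBr3 in CH2Cl2 cleaves both methyl ethers of F6 at the fragment stage, where no acid-sensitive group is present, to give 20.

*Step 12.* Base-induced loss of the aryl silyl ethers, hydrolysis of the C–Cl bond or protodeboronation may outrun transmetalation.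
- The fallback abandons the halide and the base and forms the same bond by C–H functionalisation of the chromone. It sets out from 21 and 15 and returns at 22.
- Chloride 21 is hydrodechlorinated (Pd(PPh3)4, Bu3SnH, THF) to 5,7-bis(triisopropylsilyloxy)-4H-chromen-4-one F7.
- F7 is arylated at C2 with boronate 15 in a base-free oxidative boron-Heck reaction (Pd(OAc)2, 2,9-dimethyl-1,10-phenanthroline, O2, DMF, 50 °C).
- In that reaction the aryl complex of divalent palladium adds across C2=C3 in the conjugate sense and β-hydride elimination restores the enone. This route to flavones is known, and the trisubstituted prenyl alkene is a poor competitor in it.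

**Further compounds**
F1 | step 7 | (3S,4R)-8-bromo-4-(tert-butyldimethylsilyloxy)-2,2-dimethylchroman-3-yl trifluoromethanesulfonate | Brc1cccc2c1OC(C)(C)[C@@H](OS(=O)(=O)C(F)(F)F)[C@@H]2O[Si](C)(C)C(C)(C)C
F2 | step 7 | (2S,3R)-7-bromo-3-(tert-butyldimethylsilyloxy)-2-(prop-1-en-2-yl)-2,3-dihydrobenzofuran | Brc1cccc2c1O[C@@H](C(C)=C)[C@@H]2O[Si](C)(C)C(C)(C)C
F3 | step 7 | 2-[(2R,3R)-7-bromo-3-(tert-butyldimethylsilyloxy)-2,3-dihydrobenzofuran-2-yl]propan-2-ol | Brc1cccc2c1O[C@@H](C(C)(C)O)[C@@H]2O[Si](C)(C)C(C)(C)C
F4 | step 10 | 3,5-dimethoxyphenyl 3,3-dichloroacrylate | COc1cc(OC)cc(OC(=O)C=C(Cl)Cl)c1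
F5 | step 10 | 3,3-dichloro-1-(2-hydroxy-4,6-dimethoxyphenyl)prop-2-en-1-one | COc1cc(O)c(C(=O)C=C(Cl)Cl)c(OC)c1
F6 | step 10 | 2-chloro-5,7-dimethoxy-4H-chromen-4-one | COc1cc(OC)c2c(=O)cc(Cl)oc2c1
F7 | step 12 | 5,7-bis(triisopropylsilyloxy)-4H-chromen-4-one | O=c1ccoc2cc(O[Si](C(C)C)(C(C)C)C(C)C)cc(O[Si](C(C)C)(C(C)C)C(C)C)c12
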